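Slowness is what the zeta flask shows after 3.00 d: X gains 0.9 percentage points by 5.00 d against a scatter of 0.3 points, and a slow stretch may be an end or a standing balance between two directions.

common to all: E 0.285 M

| charge | J | temperature | remark | time |
|---|---|---|---|---|
| zeta | 0.30 M | −20 °C | the very flask that is asked about, followed so far |  |
| theta | 0.60 M | −35 °C | run made earlier |  |
| flask | 0.30 M | −20 °C |  | 8.0 d |

- zeta (time / d: X / %, J / %): 1.04: 29.7, 70.6; 2.08: 38.5, 62.8; 3.00: 39.2, 60.3; 4.00: 39.7, 60.0; 5.00: 40.1, 60.8
- theta (time / d: X / %, J / %): 4.00: 19.9, 80.0; 8.00: 29.1, 71.2; 15.0: 34.6, 65.3; 25.0: 36.9, 62.3; 50.0: 37.8, 61.8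

(each reading ± 0.3 percentage points)

- Saturday's: at 8.0 d raise the temperature by 15 K, then wait 15 d
- Tuesday's: at 8.0 d add E, 100% of the amount charged, then wait 15 d
- Monday's: change nothing and wait 15 d more
- Friday's: at 8.0 d take out 90% of the X then present, then wait 15 d

- removed X is counted in
- additions bring no volume worth counting

1. X, in percent of the J first charged, at 8.0 d
2. which option adds most X ("none" when 2 percentage points or less is all one gets) (Saturday's / Tuesday's / Monday's / Friday's / none)
3. X present, with what was taken out counted in, in percent of the J first charged, after Tuesday's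
4. X present, with what was taken out counted in, in percent of the J first charged, after Friday's

We read it as a balance, J + E ⇌ X + a partner formed one for one. At 4.00 d, zeta holds [X] = 0.119 M, [J] = 0.180 M and at most [E] = 0.166 M, the charge less what X used. Their exchange quotient is 0.475; by exchange quotient, the usual reaction quotient, we mean [X] times [partner] over [J][E]. Any further loss of E in zeta makes [E] smaller and this quotient larger.

Taking out 90% of X leaves the balance to refill, and we compute only that correction, to first order in the shift: 0.0432 M, or 14 points. Our figure for Friday's is therefore 54.1%.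

The forecast differs: its ground is “I favour dying E”, and it gives 40% now, Tuesday's as best, 63% after Tuesday's and 40.2% after Friday's.

The flask gives 37.6% now and Friday's as best, with a gain of 6.5 points. Tuesday's ends at 37.7% and Friday's at 44.1%, less than our figure.

    2 E → Q (k = 4.81 × 10⁻⁴ M⁻¹ min⁻¹, Ea = 74.0 kJ mol⁻¹)
    J + E ⇌ X + G (K = 1.10, k = 0.00127 M⁻¹ min⁻¹, Ea = 62.0 kJ mol⁻¹, ΔH = −64.0 kJ mol⁻¹)
    (constants at −20 °C)

In this flask, J + E ⇌ X + G had half of its turnover up to 8.00 d behind it by 0.501 d and 2 E → Q by 1.05 d, and at 4.00 d X stood at 39.9% with E at 24.9% of its charge. While Q grew to 0.0579 M at 8.00 d, E stood at 19.7% of its charge, the backward rate was 110% of the forward, and X had fallen to 37.6%. With [E] as it then stood, the exchange quotient in this flask is 1.21, more than the 0.475 we reckoned from zeta. In the neighbouring flask with 0.075 M of J, where X stood at 61.8% at 8.00 d, it is 1.22.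

The readings were computed on assumed constants; the scatter is artificial.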